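## Structural features

The target is a linear polypropionate whose non-6-ene chain (C1–C9) carries ring A, a 6-ethyl-3,5-dimethyl-4-oxo-4H-pyran-2-yl group, on C2 and ring B, a 3,5-dimethyl-4-oxo-4H-pyran-2,6-diyl unit, on C8; the other α-carbon of ring B bears a 3-hydroxypentan-2-yl arm (C2', C3'). C2–C5 form a contiguous tetrad (CH3, OAc, CH3, OAc; 2,3-anti, 3,4-syn, 4,5-anti; all R). C6=C7 is an E trisubstituted olefin, C8 (S) is an isolated centre, and C2'/C3' are an anti pair (S,S). Three of the seven stereocentres (C2, C8, C2') are lateral carbons of a pyranone, and each ring with its lateral carbons is the skeleton of the symmetric 2,6-diethyl-3,5-dimethyl-4H-pyran-4-one, so one cheap compound contains both heterocycles. The key step exploits C8: it is bonded to C2 of ring B and to the olefinic carbon C7, so a radical at C8 is stabilised by ring B (O1–C2=C3–C4=O) and can be joined to a metal-bound C7. The lateral hydrogens are vinylogously acidic and C8–H is also allylic, so base can epimerise it or move the olefin into conjugation. The C3 acetate is β to the acidic C2–H, the C5 acetate is allylic, and the C3' hydroxyl must end free beside two acetates. The real difficulty is C8, which no neighbouring centre controls, together with the union of two fully substituted pyranone halves across the E olefin.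

## Logic of the disconnections

**28 back to 26.** The O–Si bond at C3' is cut (28 from 27), then the two O–acyl bonds at C3 and C5 (27 from 26). Acylating after the union keeps an allylic ester and a β-acyloxy group out of the metal-mediated step, and the silyl ether is what distinguishes O3' from the two oxygens that become acetates. The forward steps must use a base too weak to touch C2–H or C8–H and a fluoride source that spares an allylic acetate.

**26 to 17 and 25.** The C7–C8 bond is cut. It is the only bond between the two pyranone halves, and forming it through a planar intermediate at C8 lets a catalyst set this isolated centre at the moment of union. The gain is two halves of similar size, each holding one ring taken from 4, with C8 absent from every earlier intermediate. The forward step must control the face at C8, keep the E geometry of C6=C7, tolerate two free hydroxyls and work without base.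

**25 to 23.** The C8–Cl bond is cut, leaving the untouched ethyl group of ring B. This turns the coupling handle into a lateral C–H functionalisation. It demands deprotonation at the CH2 and not at the methine C2'.

**23 to 21.** The O–Si bond is cut (23 from 22), then the C3'–H bond (22 from 21). Both C2' and C3' are made to depend on one reduction of a ketone whose α-centre racemises freely, so no stereochemistry is needed before this point. The demand is a catalyst that reduces one enantiomer from one face while the other racemises.

**21 to 4 and 18.** The C2'–C3' bond is cut. The arm is an acyl group added to a lateral carbon of 4; because 4 is symmetric, either ethyl group gives the same product. The forward step must stop at mono-acylation, which asks for an acyl donor whose adduct survives until the quench.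

**17 to 4 and 14.** The O–Si bond at O5 is cut (17 from 16), then the C2–C3 bond (16 from 4 and 14). Ring A arrives complete in one step, and the tetrad is reduced to an aldehyde with two stereocentres. The forward step must set C3 by aldehyde control and C2 by simple diastereoselection.

**14 to 8 and 9.** Functional group changes lead back from 14 through 13 and 12 to 11, where the C4–C5 bond is cut. An anti-aldol of a propanoyl imide with an enal that already holds the vinyl bromide sets C4 and C5 and brings in C6=C7 with fixed geometry.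

**8 to 5.** The C–CH3 and C–Br bonds are cut (through 7). A syn carbometalation of an alkyne fixes the E geometry.

**4 to 1 and 2.** The two C–C bonds between the central ketone unit and the two propanoyl units and one ring C–O bond are cut (through 3); one step gives the ring used twice.

## Other disconnections considered

**Alternative 1:** the first that comes to mind. Both rings are cut at O1–C2 back to β-triketones, the chain is built by iterative aldol reactions, and the forward key step is a double cyclodehydration of the open-chain bis(triketone) A1. In A1 the centres C2, C8 and C2' are α to 1,3-dicarbonyl units and so more acidic than in the pyranones; C8 is also β,γ-unsaturated, and the C3 oxygen becomes a β-acyloxy ketone prone to elimination. Each ring would cost an aldol, an oxidation and the cyclisation. The chosen plan buys both rings in step 1 and never passes through a triketone.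

**Alternative 2:** the C6=C7 bond is cut. The forward key step is a Horner–Wadsworth–Emmons reaction of aldehyde A2 with β-ketophosphonate A3 to enone A4, followed by a hydroxyl-directed 1,3-anti reduction at C5. In A2 the C8–H lies between a formyl group and ring B, so the base needed for the olefination should racemise it. In A4 the same hydrogen is γ to an enone and lateral to ring B, which invites deconjugation. C5 needs an extra reduction and extra protecting-group traffic. The chosen plan forms C7–C8 without base and takes C5 from the aldol.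

**Alternative 3:** the C5–C6 bond is cut. The forward key step is a Nozaki–Hiyama–Kishi coupling (CrCl2, catalytic NiCl2) of vinyl iodide A5 with aldehyde A6 to the allylic alcohol A7. Addition to an α-methyl aldehyde should follow the Felkin–Anh sense and give 4,5-syn, whereas A7 needs 4,5-anti, so an oxidation and reduction would have to follow. A5 also still contains C8, for which this plan offers no control, so the hardest centre is only moved into a fragment synthesis.

Key step: step 14

Assumption: pyranone 4 is prepared and not bought, and the antipode of the bis(oxazoline) ligand that delivers 8S in step 14 is fixed by a trial coupling; neither choice changes any other step.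

## Route

Step 1
Reactants: 1 pentan-3-one; 2 propanoic anhydride
Product: 4 2,6-diethyl-3,5-dimethyl-4H-pyran-4-one, via 4,6-dimethylnonane-3,5,7-trione 3 (not isolated)
Conditions: polyphosphoric acid, 100–130 °C
Reagents that add atoms: none
Why: Acid-mediated double C-acylation of the ketone at both α-carbons gives the 1,3,5-triketone 3, which cyclodehydrates in the same medium to the fully substituted pyranone; the product is symmetric, so no selectivity question arises.

Step 2
Reactants: 5 prop-2-yn-1-ol
Product: 7 (2E)-3-bromo-2-methylprop-2-en-1-ol, via alkenylalane 6 (not isolated)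
Conditions: Me3Al, Cp2ZrCl2 (0.25 equiv), CH2Cl2, 0 °C to rt; then N-bromosuccinimide, THF, −30 to 0 °C
Reagents that add atoms: trimethylaluminium, C[Al](C)C; N-bromosuccinimide, O=C1CCC(=O)N1Br
Why: Negishi zirconium-catalysed carboalumination adds CH3 and Al syn across the alkyne with aluminium on the terminal carbon; bromodealumination with retention should give the E vinyl bromide that fixes the C6=C7 geometry of the target.

Step 3
Reactants: 7 (2E)-3-bromo-2-methylprop-2-en-1-ol
Product: 8 (2E)-3-bromo-2-methylprop-2-enal
Conditions: MnO2, CH2Cl2, rt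
Reagents that add atoms: none
Why: Selective oxidation of an allylic alcohol on the MnO2 surface; the neutral conditions should leave the olefin geometry and the vinyl bromide untouched.

Step 4
Reactants: 8 (2E)-3-bromo-2-methylprop-2-enal; 9 (4R)-4-benzyl-3-propanoyl-1,3-oxazolidin-2-one
Product: 11 (4R)-4-benzyl-3-[(2S,3R,4E)-5-bromo-3-hydroxy-2,4-dimethylpent-4-enoyl]-1,3-oxazolidin-2-one, via trimethylsilyl ether 10 (not isolated)
Conditions: MgCl2 (0.1 equiv), Et3N, Me3SiCl, EtOAc, rt; then CF3CO2H (cat.), MeOH
Reagents that add atoms: chlorotrimethylsilane, C[Si](C)(C)Cl (its silyl group stays in 10 only and is lost on the way to 11)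
Why: Magnesium halide-catalysed anti-aldol of the N-propanoyl oxazolidinone: the chelated magnesium Z-enolate adds to the non-enolisable enal through a boat-like transition state on the face away from the benzyl group, and silylation of the aldolate to 10 turns the catalyst over. This sets C4 and C5 of the target (anti) in one step; acidic methanol then frees the alcohol.

Step 5
Reactants: 11 (4R)-4-benzyl-3-[(2S,3R,4E)-5-bromo-3-hydroxy-2,4-dimethylpent-4-enoyl]-1,3-oxazolidin-2-one
Product: 12 (2S,3R,4E)-5-bromo-3-hydroxy-N-methoxy-N,2,4-trimethylpent-4-enamide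
Conditions: MeNHOMe·HCl, Me3Al, CH2Cl2, −10 °C to rt
Reagents that add atoms: N,O-dimethylhydroxylamine hydrochloride, CNOC.Cl
Why: Weinreb transamination of the imide by the aluminium amide formed in the flask; the free β-hydroxyl, as its aluminium alkoxide, steers attack to the exocyclic carbonyl, and neither stereocentre is touched.

Step 6
Reactants: 12 (2S,3R,4E)-5-bromo-3-hydroxy-N-methoxy-N,2,4-trimethylpent-4-enamide
Product: 13 (2S,3R,4E)-5-bromo-N-methoxy-N,2,4-trimethyl-3-(triethylsilyloxy)pent-4-enamide
Conditions: Et3SiOTf, 2,6-lutidine, CH2Cl2, −78 to 0 °C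
Reagents that add atoms: triethylsilyl trifluoromethanesulfonate, CC[Si](CC)(CC)OS(=O)(=O)C(F)(F)F
Why: Standard silylation of a secondary allylic alcohol; the triethylsilyl group masks O5 through the hydride and dienolate steps that follow and is easily removed afterwards.

Step 7
Reactants: 13 (2S,3R,4E)-5-bromo-N-methoxy-N,2,4-trimethyl-3-(triethylsilyloxy)pent-4-enamide
Product: 14 (2S,3R,4E)-5-bromo-2,4-dimethyl-3-(triethylsilyloxy)pent-4-enal
Conditions: iBu2AlH, THF, −78 °C; aqueous potassium sodium tartrate work-up
Reagents that add atoms: none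
Why: Reduction of a Weinreb amide stops at the aldehyde oxidation level at −78 °C, and the cold buffered work-up should leave the α-stereocentre (C4 of the target) intact.

Step 8
Reactants: 4 2,6-diethyl-3,5-dimethyl-4H-pyran-4-one; 14 (2S,3R,4E)-5-bromo-2,4-dimethyl-3-(triethylsilyloxy)pent-4-enal
Product: 16 2-[(2R,3R,4R,5R,6E)-7-bromo-3-hydroxy-4,6-dimethyl-5-(triethylsilyloxy)hept-6-en-2-yl]-6-ethyl-3,5-dimethyl-4H-pyran-4-one, via lithium lateral dienolate 15 (not isolated)
Conditions: LiN(SiMe3)2, THF, −78 °C; then 14, −78 °C; AcOH quench at −78 °C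
Reagents that add atoms: lithium bis(trimethylsilyl)amide, [Li+].C[Si](C)(C)[N-][Si](C)(C)C (lithium of 15 only)
Why: Lateral (vinylogous) aldol addition: lithium dienolate 15 of the symmetric pyranone reacts at its exocyclic carbon with the aldehyde and forms C2–C3 with ring A already complete; lithium is chosen because its tight aldolate resists retro-aldol until the cold quench. C3 should follow the Felkin–Anh preference of the α-methyl aldehyde, reinforced by the anti β-silyloxy group (3,4-syn, 3,5-anti). C2 (2,3-anti) is expected from an open transition state in which the aldehyde chain avoids the ring methyl next to the lateral carbon, and this is the less secure element.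

Step 9
Reactants: 16 2-[(2R,3R,4R,5R,6E)-7-bromo-3-hydroxy-4,6-dimethyl-5-(triethylsilyloxy)hept-6-en-2-yl]-6-ethyl-3,5-dimethyl-4H-pyran-4-one
Product: 17 2-[(2R,3R,4R,5R,6E)-7-bromo-3,5-dihydroxy-4,6-dimethylhept-6-en-2-yl]-6-ethyl-3,5-dimethyl-4H-pyran-4-one
Conditions: HF·pyridine, pyridine, THF, 0 °C
Reagents that add atoms: none
Why: Buffered fluoride cleavage of the silyl ether; the diol is the form in which this half enters the coupling, so that no allylic ester meets low-valent nickel.

Step 10
Reactants: 4 2,6-diethyl-3,5-dimethyl-4H-pyran-4-one; 18 N-methoxy-N-methylpropanamide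
Product: 21 2-ethyl-3,5-dimethyl-6-(3-oxopentan-2-yl)-4H-pyran-4-one (racemic), via sodium lateral dienolate 19 (not isolated), via sodium hemiaminal alkoxide 20 (not isolated)
Conditions: NaN(SiMe3)2, THF, −78 °C; then 18, −78 °C; AcOH quench at −78 °C
Reagents that add atoms: sodium bis(trimethylsilyl)amide, [Na+].C[Si](C)(C)[N-][Si](C)(C)C (sodium of 19 and 20 only)
Why: Lateral acylation of a vinylogous enolate with a Weinreb amide: the sodium amide base gives dienolate 19, which is more ionic and therefore more nucleophilic than its lithium counterpart, so addition to the weakly electrophilic amide should be complete at −78 °C. At that temperature the N-methoxy-chelated tetrahedral adduct 20 survives until the cold quench, so the more acidic ketone 21 is never present beside the dienolate and over-reaction is excluded. The new centre is formed racemic on purpose.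

Step 11
Reactants: 21 2-ethyl-3,5-dimethyl-6-(3-oxopentan-2-yl)-4H-pyran-4-one (racemic)
Product: 22 2-ethyl-6-[(2S,3S)-3-hydroxypentan-2-yl]-3,5-dimethyl-4H-pyran-4-one
Conditions: ketoreductase (NADPH-dependent, Prelog-selective, from a screening panel), NADP+ (cat.), iPrOH, DMSO (10 vol %), potassium phosphate buffer pH 8, 30 °C
Reagents that add atoms: none
Why: Enzymatic dynamic kinetic resolution: 21 racemises through its enol because C2'–H lies between the ketone and C6 of ring B (a vinylogous 1,3-dicarbonyl), while the ketoreductase reduces one enantiomer from one carbonyl face, so C2' and C3' are set together as the anti (S,S) pair. An ethyl ketone with one bulky α-substituent is the small/large pattern this enzyme class accepts; the enzyme is chosen by screening.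

Step 12
Reactants: 22 2-ethyl-6-[(2S,3S)-3-hydroxypentan-2-yl]-3,5-dimethyl-4H-pyran-4-one
Product: 23 2-ethyl-3,5-dimethyl-6-[(2S,3S)-3-(triethylsilyloxy)pentan-2-yl]-4H-pyran-4-one
Conditions: Et3SiCl, imidazole, DMF, 0 °C to rt
Reagents that add atoms: chlorotriethylsilane, CC[Si](CC)(CC)Cl
Why: Silylation under near-neutral conditions; the ether protects O3' during the lateral metalation and marks it as the one hydroxyl that is freed at the end.

Step 13
Reactants: 23 2-ethyl-3,5-dimethyl-6-[(2S,3S)-3-(triethylsilyloxy)pentan-2-yl]-4H-pyran-4-one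
Product: 25 2-[(1RS)-1-chloroethyl]-3,5-dimethyl-6-[(2S,3S)-3-(triethylsilyloxy)pentan-2-yl]-4H-pyran-4-one, via lithium lateral dienolate 24 (not isolated)
Conditions: LiN(SiMe3)2, THF, −78 °C; then transfer into C2Cl6, THF, −78 °C
Reagents that add atoms: hexachloroethane, ClC(Cl)(Cl)C(Cl)(Cl)Cl; lithium bis(trimethylsilyl)amide, [Li+].C[Si](C)(C)[N-][Si](C)(C)C (lithium of 24 only)
Why: The bulky amide base should deprotonate the CH2 of the remaining ethyl group in preference to the hindered methine C2', and dienolate 24 is chlorinated at its exocyclic carbon (electrophilic α-halogenation of an enolate); inverse addition limits proton transfer to the more acidic product. The configuration at the C–Cl carbon does not matter because step 14 is stereoconvergent.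

Step 14
Reactants: 17 2-[(2R,3R,4R,5R,6E)-7-bromo-3,5-dihydroxy-4,6-dimethylhept-6-en-2-yl]-6-ethyl-3,5-dimethyl-4H-pyran-4-one; 25 2-[(1RS)-1-chloroethyl]-3,5-dimethyl-6-[(2S,3S)-3-(triethylsilyloxy)pentan-2-yl]-4H-pyran-4-one
Product: 26 2-[(2R,3R,4R,5R,6E,8S)-8-{3,5-dimethyl-4-oxo-6-[(2S,3S)-3-(triethylsilyloxy)pentan-2-yl]-4H-pyran-2-yl}-3,5-dihydroxy-4,6-dimethylnon-6-en-2-yl]-6-ethyl-3,5-dimethyl-4H-pyran-4-one
Conditions: NiCl2(MeOCH2CH2OMe) (10 mol %), cyclopropane-1,1-diyl-bridged bis(indano-oxazoline) ligand (11 mol %, antipode giving 8S), manganese powder, NaI (0.5 equiv), N,N-dimethylacetamide, 0 °C; 25 in excess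
Reagents that add atoms: none
Why: Zerovalent nickel bound to the bis(oxazoline) inserts into the C7–Br bond of 17 with retention of the E geometry, while a low-valent nickel species abstracts chlorine from either epimer of 25 to give one planar lateral radical, delocalised over C2=C3–C4=O and the ring oxygen of ring B; the radical is captured at nickel, the C7–C8 bond forms by reductive elimination from trivalent nickel, and manganese returns the catalyst to the zerovalent state. The closest known reaction type is the nickel/bis(oxazoline)-catalysed enantioconvergent reductive cross-coupling of vinyl bromides with racemic secondary benzylic chlorides; here the pyranone takes the place of the arene as the radical-stabilising group. No ring is closed. The one new stereocentre, C8, is set by the chiral ligand during radical capture and reductive elimination, so both epimers of 25 should converge on 8S; the nearest resident centres (C5 on the vinyl partner, C2' across ring B) are three and four bonds away and should at most modulate the ligand's preference. Cross-selectivity over homocoupling rests on the different activation modes of the partners, two-electron insertion at the sp2 C–Br bond and one-electron abstraction at the sp3 C–Cl bond. Bonding at the lateral carbon, not at ring carbon C3, is expected because C3 carries a methyl group and bonding there would break the pyranone conjugation. No base is present, so the acidic hydrogens at C2, C8 and C2' and the E olefin should stay untouched, and the free hydroxyls at C3 and C5 are tolerated where an allylic acetate might ionise.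

Step 15
Reactants: 26 2-[(2R,3R,4R,5R,6E,8S)-8-{3,5-dimethyl-4-oxo-6-[(2S,3S)-3-(triethylsilyloxy)pentan-2-yl]-4H-pyran-2-yl}-3,5-dihydroxy-4,6-dimethylnon-6-en-2-yl]-6-ethyl-3,5-dimethyl-4H-pyran-4-one
Product: 27 (2R,3R,4R,5R,6E,8S)-8-{3,5-dimethyl-4-oxo-6-[(2S,3S)-3-(triethylsilyloxy)pentan-2-yl]-4H-pyran-2-yl}-2-(6-ethyl-3,5-dimethyl-4-oxo-4H-pyran-2-yl)-4,6-dimethylnon-6-ene-3,5-diyl diacetate
Conditions: Ac2O, pyridine, 4-(dimethylamino)pyridine (cat.), CH2Cl2, 0 °C to rt
Reagents that add atoms: acetic anhydride, CC(=O)OC(C)=O
Why: Nucleophile-catalysed acylation of both secondary hydroxyls; pyridine is far too weak a base to deprotonate C2–H or C8–H, so neither elimination of the C3 acetate nor epimerisation is expected.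

Step 16
Reactants: 27 (2R,3R,4R,5R,6E,8S)-8-{3,5-dimethyl-4-oxo-6-[(2S,3S)-3-(triethylsilyloxy)pentan-2-yl]-4H-pyran-2-yl}-2-(6-ethyl-3,5-dimethyl-4-oxo-4H-pyran-2-yl)-4,6-dimethylnon-6-ene-3,5-diyl diacetate
Product: 28 (2R,3R,4R,5R,6E,8S)-2-(6-ethyl-3,5-dimethyl-4-oxo-4H-pyran-2-yl)-8-{6-[(2S,3S)-3-hydroxypentan-2-yl]-3,5-dimethyl-4-oxo-4H-pyran-2-yl}-4,6-dimethylnon-6-ene-3,5-diyl diacetate (CNP0188089.1)
Conditions: HF·pyridine, pyridine, THF, 0 °C
Reagents that add atoms: none
Why: Buffered fluoride removes the triethylsilyl ether from O3'; the acetates, including the allylic one at C5, are stable to these conditions, and no base is present that could shift an acetyl group or epimerise a lateral centre.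

## Compound list

1 | pentan-3-one | CCC(=O)CC | starting material
2 | propanoic anhydride | CCC(=O)OC(=O)CC | starting material
3 | 4,6-dimethylnonane-3,5,7-trione (stereoisomer mixture) | CCC(=O)C(C)C(=O)C(C)C(=O)CC | intermediate (not isolated)
4 | 2,6-diethyl-3,5-dimethyl-4H-pyran-4-one | CCc1oc(CC)c(C)c(=O)c1C | intermediate
5 | prop-2-yn-1-ol | C#CCO | starting material
6 | [(1E)-3-(dimethylalumanyloxy)-2-methylprop-1-en-1-yl]dimethylalumane | C[Al](C)/C=C(\C)CO[Al](C)C | intermediate (not isolated)
7 | (2E)-3-bromo-2-methylprop-2-en-1-ol | OC/C(C)=C/Br | intermediate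
8 | (2E)-3-bromo-2-methylprop-2-enal | O=C/C(C)=C/Br | intermediate
9 | (4R)-4-benzyl-3-propanoyl-1,3-oxazolidin-2-one | O=C1OC[C@@H](Cc2ccccc2)N1C(=O)CC | starting material
10 | (4R)-4-benzyl-3-[(2S,3R,4E)-5-bromo-2,4-dimethyl-3-(trimethylsilyloxy)pent-4-enoyl]-1,3-oxazolidin-2-one | O=C1OC[C@@H](Cc2ccccc2)N1C(=O)[C@@H](C)[C@@H](O[Si](C)(C)C)/C(C)=C/Br | intermediate (not isolated)
11 | (4R)-4-benzyl-3-[(2S,3R,4E)-5-bromo-3-hydroxy-2,4-dimethylpent-4-enoyl]-1,3-oxazolidin-2-one | O=C1OC[C@@H](Cc2ccccc2)N1C(=O)[C@@H](C)[C@@H](O)/C(C)=C/Br | intermediate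
12 | (2S,3R,4E)-5-bromo-3-hydroxy-N-methoxy-N,2,4-trimethylpent-4-enamide | CON(C)C(=O)[C@@H](C)[C@@H](O)/C(C)=C/Br | intermediate
13 | (2S,3R,4E)-5-bromo-N-methoxy-N,2,4-trimethyl-3-(triethylsilyloxy)pent-4-enamide | CON(C)C(=O)[C@@H](C)[C@@H](O[Si](CC)(CC)CC)/C(C)=C/Br | intermediate
14 | (2S,3R,4E)-5-bromo-2,4-dimethyl-3-(triethylsilyloxy)pent-4-enal | O=C[C@@H](C)[C@@H](O[Si](CC)(CC)CC)/C(C)=C/Br | intermediate
15 | lithium 6-ethyl-2-[(Z)-ethylidene]-3,5-dimethyl-2H-pyran-4-olate | [Li+].C/C=C1\OC(CC)=C(C)C([O-])=C1C | intermediate (not isolated)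
16 | 2-[(2R,3R,4R,5R,6E)-7-bromo-3-hydroxy-4,6-dimethyl-5-(triethylsilyloxy)hept-6-en-2-yl]-6-ethyl-3,5-dimethyl-4H-pyran-4-one | CCc1oc([C@H](C)[C@H](O)[C@@H](C)[C@@H](O[Si](CC)(CC)CC)/C(C)=C/Br)c(C)c(=O)c1C | intermediate
17 | 2-[(2R,3R,4R,5R,6E)-7-bromo-3,5-dihydroxy-4,6-dimethylhept-6-en-2-yl]-6-ethyl-3,5-dimethyl-4H-pyran-4-one | CCc1oc([C@H](C)[C@H](O)[C@@H](C)[C@@H](O)/C(C)=C/Br)c(C)c(=O)c1C | intermediate
18 | N-methoxy-N-methylpropanamide | CCC(=O)N(C)OC | starting material
19 | sodium 6-ethyl-2-[(Z)-ethylidene]-3,5-dimethyl-2H-pyran-4-olate | [Na+].C/C=C1\OC(CC)=C(C)C([O-])=C1C | intermediate (not isolated)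
20 | sodium 2-(6-ethyl-3,5-dimethyl-4-oxo-4H-pyran-2-yl)-3-[methoxy(methyl)amino]pentan-3-olate (stereoisomer mixture) | [Na+].CCc1oc(C(C)C([O-])(CC)N(C)OC)c(C)c(=O)c1C | intermediate (not isolated)
21 | 2-ethyl-3,5-dimethyl-6-(3-oxopentan-2-yl)-4H-pyran-4-one (racemic) | CCC(=O)C(C)c1oc(CC)c(C)c(=O)c1C | intermediate
22 | 2-ethyl-6-[(2S,3S)-3-hydroxypentan-2-yl]-3,5-dimethyl-4H-pyran-4-one | CCc1oc([C@@H](C)[C@@H](O)CC)c(C)c(=O)c1C | intermediate
23 | 2-ethyl-3,5-dimethyl-6-[(2S,3S)-3-(triethylsilyloxy)pentan-2-yl]-4H-pyran-4-one | CCc1oc([C@@H](C)[C@@H](O[Si](CC)(CC)CC)CC)c(C)c(=O)c1C | intermediate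
24 | lithium 2-[(Z)-ethylidene]-3,5-dimethyl-6-[(2S,3S)-3-(triethylsilyloxy)pentan-2-yl]-2H-pyran-4-olate | [Li+].C/C=C1\OC([C@@H](C)[C@@H](O[Si](CC)(CC)CC)CC)=C(C)C([O-])=C1C | intermediate (not isolated)
25 | 2-[(1RS)-1-chloroethyl]-3,5-dimethyl-6-[(2S,3S)-3-(triethylsilyloxy)pentan-2-yl]-4H-pyran-4-one (both epimers at the C–Cl carbon) | CC(Cl)c1oc([C@@H](C)[C@@H](O[Si](CC)(CC)CC)CC)c(C)c(=O)c1C | intermediate
26 | 2-[(2R,3R,4R,5R,6E,8S)-8-{3,5-dimethyl-4-oxo-6-[(2S,3S)-3-(triethylsilyloxy)pentan-2-yl]-4H-pyran-2-yl}-3,5-dihydroxy-4,6-dimethylnon-6-en-2-yl]-6-ethyl-3,5-dimethyl-4H-pyran-4-one | CCc1oc([C@H](C)[C@H](O)[C@@H](C)[C@@H](O)/C(C)=C/[C@H](C)c2oc([C@@H](C)[C@@H](O[Si](CC)(CC)CC)CC)c(C)c(=O)c2C)c(C)c(=O)c1C | intermediate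
27 | (2R,3R,4R,5R,6E,8S)-8-{3,5-dimethyl-4-oxo-6-[(2S,3S)-3-(triethylsilyloxy)pentan-2-yl]-4H-pyran-2-yl}-2-(6-ethyl-3,5-dimethyl-4-oxo-4H-pyran-2-yl)-4,6-dimethylnon-6-ene-3,5-diyl diacetate | CCc1oc([C@H](C)[C@H](OC(C)=O)[C@@H](C)[C@@H](OC(C)=O)/C(C)=C/[C@H](C)c2oc([C@@H](C)[C@@H](O[Si](CC)(CC)CC)CC)c(C)c(=O)c2C)c(C)c(=O)c1C | intermediate
28 | (2R,3R,4R,5R,6E,8S)-2-(6-ethyl-3,5-dimethyl-4-oxo-4H-pyran-2-yl)-8-{6-[(2S,3S)-3-hydroxypentan-2-yl]-3,5-dimethyl-4-oxo-4H-pyran-2-yl}-4,6-dimethylnon-6-ene-3,5-diyl diacetate | CCc1oc([C@H](C)[C@H](OC(C)=O)[C@@H](C)[C@@H](OC(C)=O)/C(C)=C/[C@H](C)c2oc([C@@H](C)[C@@H](O)CC)c(C)c(=O)c2C)c(C)c(=O)c1C | target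

## Step count and least certain steps

Total: 16 steps. Longest linear sequence: 11 steps (5 → 7 → 8 → 11 → 12 → 13 → 14 → 16 → 17 → 26 → 27 → 28, steps 2–9 and 14–16).

**Step 14 (key step).** The most likely failure is poor facial selectivity at C8, because the ligand's preference may be opposed by the allylic C5 centre of the vinyl partner or weakened by the unusual radical. Two further risks are reductive dimerisation of the lateral radical and loss of hydrogen chloride from the chloride before it is activated. Fallback, from 25 back to 26: insertion of zinc dust (activated with LiCl, THF) into 25 gives the lateral zinc reagent F1, a vinylogous Reformatsky reagent. F1 is joined to 17 by a Negishi coupling under Pd(OAc)2 and the phosphine SPhos, a coupling type that tolerates free hydroxyls on the halide. C8 is then formed without control, and 26 is separated by chromatography from its C8 epimer F2.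

**Step 8.** The most likely failure is low simple diastereoselection between C2 and C3. The metal sits on the remote O4 of the dienolate, so the addition runs through an open transition state whose anti preference is only a steric argument; reversal of the aldol on warming is a second risk. Fallback, from 14 back to 17, which builds ring A in the classical way on an anti-aldol ester: 2,6-dimethylphenyl propanoate F3 is made from 2,6-dimethylphenol and propanoyl chloride. F3 is deprotonated with LiN(iPr)2 (THF, −78 °C) and added to 14; the E ester enolate reacts through a closed transition state in the anti and Felkin–Anh sense to give anti-aldol ester F4. Silylation (Et3SiOTf, 2,6-lutidine) gives bis-silyl ether F5. Commercial 4-methylheptane-3,5-dione, doubly deprotonated with LiN(iPr)2, is acylated at its terminal carbon by F5 to give triketone F6. Cyclodehydration with PPh3/CCl4 gives bis-silyl pyranone F7, and HF·pyridine then gives 17.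

**Step 13.** The most likely failure is competing deprotonation at the methine C2', which would epimerise that centre or expel the β-silyloxy group; over-chlorination through proton exchange with the more acidic product is a second risk. Fallback, from 22 back to 25: the free alcohol 22 is treated with two equivalents of LiN(SiMe3)2. The alkoxide formed first places a negative charge next to C2' and steers the second deprotonation to the distant ethyl group. Chlorination with C2Cl6 gives chloro alcohol F8, and silylation (Et3SiCl, imidazole) gives 25.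

**Step 11.** The most likely failure is that no enzyme of the panel combines the anti sense with the required absolute sense, or that racemisation of the ketone is too slow at a pH the enzyme tolerates, so the reduction stalls as a simple kinetic resolution. Fallback, from 4 back to 22: lateral aldol of 4 with propanal under the conditions of step 8 gives the aldol mixture F9. Its racemic anti pair is separated from the syn pair by chromatography and resolved by lipase-catalysed acylation (Candida antarctica lipase B, vinyl acetate). By the usual preference of this lipase for the enantiomer with R configuration at the carbinol, the (2R,3R) alcohol should be acylated to acetate F10 and 22 left unreacted.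

## Further compounds

F1 | step 14 | chlorido{1-[3,5-dimethyl-4-oxo-6-[(2S,3S)-3-(triethylsilyloxy)pentan-2-yl]-4H-pyran-2-yl]ethyl}zinc (both epimers at the zinc-bearing carbon) | CC([Zn]Cl)c1oc([C@@H](C)[C@@H](O[Si](CC)(CC)CC)CC)c(C)c(=O)c1C
F2 | step 14 | (8R) epimer of 26 | CCc1oc([C@H](C)[C@H](O)[C@@H](C)[C@@H](O)/C(C)=C/[C@@H](C)c2oc([C@@H](C)[C@@H](O[Si](CC)(CC)CC)CC)c(C)c(=O)c2C)c(C)c(=O)c1C
F3 | step 8 | 2,6-dimethylphenyl propanoate | CCC(=O)Oc1c(C)cccc1C
F4 | step 8 | 2,6-dimethylphenyl (2R,3R,4R,5R,6E)-7-bromo-3-hydroxy-2,4,6-trimethyl-5-(triethylsilyloxy)hept-6-enoate | Cc1cccc(C)c1OC(=O)[C@H](C)[C@H](O)[C@@H](C)[C@@H](O[Si](CC)(CC)CC)/C(C)=C/Br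
F5 | step 8 | 2,6-dimethylphenyl (2R,3R,4R,5R,6E)-7-bromo-2,4,6-trimethyl-3,5-bis(triethylsilyloxy)hept-6-enoate | Cc1cccc(C)c1OC(=O)[C@H](C)[C@H](O[Si](CC)(CC)CC)[C@@H](C)[C@@H](O[Si](CC)(CC)CC)/C(C)=C/Br
F6 | step 8 | (8R,9R,10R,11R,12E)-13-bromo-4,6,8,10,12-pentamethyl-9,11-bis(triethylsilyloxy)tridec-12-ene-3,5,7-trione (mixture at C4 and C6) | CCC(=O)C(C)C(=O)C(C)C(=O)[C@H](C)[C@H](O[Si](CC)(CC)CC)[C@@H](C)[C@@H](O[Si](CC)(CC)CC)/C(C)=C/Br
F7 | step 8 | 2-[(2R,3R,4R,5R,6E)-7-bromo-4,6-dimethyl-3,5-bis(triethylsilyloxy)hept-6-en-2-yl]-6-ethyl-3,5-dimethyl-4H-pyran-4-one | CCc1oc([C@H](C)[C@H](O[Si](CC)(CC)CC)[C@@H](C)[C@@H](O[Si](CC)(CC)CC)/C(C)=C/Br)c(C)c(=O)c1C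
F8 | step 13 | 2-[(1RS)-1-chloroethyl]-6-[(2S,3S)-3-hydroxypentan-2-yl]-3,5-dimethyl-4H-pyran-4-one | CC(Cl)c1oc([C@@H](C)[C@@H](O)CC)c(C)c(=O)c1C
F9 | step 11 | 2-ethyl-6-(3-hydroxypentan-2-yl)-3,5-dimethyl-4H-pyran-4-one (mixture of the four stereoisomers) | CCc1oc(C(C)C(O)CC)c(C)c(=O)c1C
F10 | step 11 | (2R,3R)-2-(6-ethyl-3,5-dimethyl-4-oxo-4H-pyran-2-yl)pentan-3-yl acetate | CCc1oc([C@H](C)[C@H](OC(C)=O)CC)c(C)c(=O)c1C
A1 | alternative 1 | open-chain bis(1,3,5-triketone) corresponding to 27 with both pyranone rings opened (centres between the ketones unspecified) | CCC(=O)C(C)C(=O)C(C)C(=O)[C@H](C)[C@H](OC(C)=O)[C@@H](C)[C@@H](OC(C)=O)/C(C)=C/[C@H](C)C(=O)C(C)C(=O)C(C)C(=O)[C@@H](C)[C@@H](O[Si](CC)(CC)CC)CC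
A2 | alternative 2 | (2R)-2-{3,5-dimethyl-4-oxo-6-[(2S,3S)-3-(triethylsilyloxy)pentan-2-yl]-4H-pyran-2-yl}propanal (ring B aldehyde, C7 as formyl carbon) | O=C[C@H](C)c1oc([C@@H](C)[C@@H](O[Si](CC)(CC)CC)CC)c(C)c(=O)c1C
A3 | alternative 2 | ring A β-ketophosphonate: diethyl phosphonate on C6, ketone at C5, triethylsilyl ether at O3 (mixture at C6) | CCc1oc([C@H](C)[C@H](O[Si](CC)(CC)CC)[C@@H](C)C(=O)C(C)P(=O)(OCC)OCC)c(C)c(=O)c1C
A4 | alternative 2 | C5 ketone (6E enone) carrying both pyranones, bis(triethylsilyl) ether at O3 and O3' | CCc1oc([C@H](C)[C@H](O[Si](CC)(CC)CC)[C@@H](C)C(=O)/C(C)=C/[C@H](C)c2oc([C@@H](C)[C@@H](O[Si](CC)(CC)CC)CC)c(C)c(=O)c2C)c(C)c(=O)c1C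
A5 | alternative 3 | 2-[(2S,3E)-4-iodopent-3-en-2-yl]-3,5-dimethyl-6-[(2S,3S)-3-(triethylsilyloxy)pentan-2-yl]-4H-pyran-4-one | I/C(C)=C/[C@H](C)c1oc([C@@H](C)[C@@H](O[Si](CC)(CC)CC)CC)c(C)c(=O)c1C
A6 | alternative 3 | ring A aldehyde: C2–C4 segment with C5 as formyl carbon and triethylsilyl ether at O3 | CCc1oc([C@H](C)[C@H](O[Si](CC)(CC)CC)[C@@H](C)C=O)c(C)c(=O)c1C
A7 | alternative 3 | (5R) allylic alcohol carrying both pyranones, bis(triethylsilyl) ether at O3 and O3' | CCc1oc([C@H](C)[C@H](O[Si](CC)(CC)CC)[C@@H](C)[C@@H](O)/C(C)=C/[C@H](C)c2oc([C@@H](C)[C@@H](O[Si](CC)(CC)CC)CC)c(C)c(=O)c2C)c(C)c(=O)c1C
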